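**Plan**
- Retrosynthesis: remove the silyl groups; take out C3 with its aroyl group (cut C2–C3 and C3–C4, join C2–C4) to reach a bicyclo[3.2.1]octane-6,7,8-trione and an aroyl diazomethane; cut C1–C2 (intramolecular Claisen); cut C5–C6 (the C8–C7–C6 unit with its prenyl and gem-dimethyl groups is a cyclised lavandulyl group); build the open chain by acetoacetate alkylations and an oxalate Claisen.
- Forward ring order: acyclic 2,4-dioxo ester → cyclohexanone (C5–C6) → bicyclo[3.2.1]octane-6,7,8-trione (C1–C2) → bicyclo[3.3.1]nonane by one-carbon enlargement of the five-membered ring C1–C2–C4–C5–C9.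
- Enabling feature: C3 lies between the carbonyl carbons C2 and C4, each bound to a quaternary bridgehead (C1, C5). Without C3 that ring is a non-enolisable vicinal diketone, and insertion of a diazo carbon into its C2–C4 bond gives the same 2-aroyl-1,3-dione whichever carbonyl is attacked.
- Stereochemistry: both lavandulyl units come from (S)-lavandulol (auxiliary-controlled alkylation). One stays as the side chain, the other becomes C8–C7–C6 and fixes C7. C5 is set in the carbocyclisation (the chelated enol keeps the C4 acyl group equatorial, cis to the equatorial prenyl group). C1 is set by the Claisen closure, which can only bridge cis.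
- Protecting groups: TES on the tertiary alcohol, TBS on the catechol, removed together in the last step.

Key step: step 15

Assumption: the β-triketone is drawn as one enol tautomer and the tautomers interconvert; numbering used throughout is C1 (lavandulyl bridgehead), C2 (C–OH), C3, C4 (C=O), C5 (other bridgehead), C6 (CMe2), C7 (CH-prenyl), C8 (CH2), C9 (bridging C=O); "lavandulyl" means the CH2-bound group with the configuration of (S)-lavandulol.

**Route**

Step 1
Reactants: 1 (S)-4-benzyl-1,3-oxazolidin-2-one; 2 3-methylbut-2-enoyl chloride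
Product: 3 (S)-4-benzyl-3-(3-methylbut-2-enoyl)-1,3-oxazolidin-2-one
Conditions: n-BuLi, THF, −78 °C; then 2, −78 → 0 °C
Reagents that add atoms: none
Why: N-acylation of the lithiated oxazolidinone by the acid chloride (standard imide formation), no stereocentre is made.

Step 2
Reactants: 3 (S)-4-benzyl-3-(3-methylbut-2-enoyl)-1,3-oxazolidin-2-one; 4 prenyl bromide (1-bromo-3-methylbut-2-ene)
Product: 5 (S)-4-benzyl-3-[(2S)-5-methyl-2-(prop-1-en-2-yl)hex-4-enoyl]-1,3-oxazolidin-2-one
Conditions: NaHMDS, THF, −78 °C; then 4, −78 → −40 °C
Reagents that add atoms: none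
Why: γ-deprotonation gives the chelated (Z)-dienolate, which should be alkylated at the α-carbon on the face away from the benzyl group (deconjugative Evans asymmetric alkylation), setting the (2S) lavandulyl stereocentre.

Step 3
Reactants: 5 (S)-4-benzyl-3-[(2S)-5-methyl-2-(prop-1-en-2-yl)hex-4-enoyl]-1,3-oxazolidin-2-one
Product: 6 (S)-lavandulol, (2S)-5-methyl-2-(prop-1-en-2-yl)hex-4-en-1-ol
Conditions: LiBH4, MeOH (1 equiv), Et2O, 0 °C
Reagents that add atoms: none
Why: reductive cleavage of the N-acyl oxazolidinone to the primary alcohol, which should leave the non-conjugated α-stereocentre untouched and return the auxiliary.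

Step 4
Reactants: 6 (S)-lavandulol
Product: 7 (S)-lavandulyl iodide, (3S)-3-(iodomethyl)-2,6-dimethylhepta-1,5-diene
Conditions: I2, PPh3, imidazole, CH2Cl2, 0 °C → rt
Reagents that add atoms: iodine, II
Why: Garegg–Samuelsson (Appel-type) iodination by SN2 at the primary carbon, the stereocentre is not involved.

Step 5
Reactants: 8 3-methylbutane-1,3-diol
Product: 9 4-iodo-2-methylbutan-2-ol
Conditions: I2, PPh3, imidazole, THF, 0 °C
Reagents that add atoms: iodine, II
Why: Garegg–Samuelsson iodination is selective for the primary hydroxyl group over the tertiary one.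

Step 6
Reactants: 9 4-iodo-2-methylbutan-2-ol
Product: 10 triethyl[(4-iodo-2-methylbutan-2-yl)oxy]silane
Conditions: TESOTf, 2,6-lutidine, CH2Cl2, −78 → 0 °C
Reagents that add atoms: triethylsilyl trifluoromethanesulfonate, CC[Si](CC)(CC)OS(=O)(=O)C(F)(F)F
Why: silyl triflate/lutidine silylation is the standard way to protect a tertiary alcohol.

Step 7
Reactants: 11 3,4-dihydroxybenzoic acid
Product: 12 tert-butyldimethylsilyl 3,4-bis(tert-butyldimethylsilyloxy)benzoate
Conditions: TBSCl, imidazole, DMF, rt
Reagents that add atoms: tert-butyldimethylsilyl chloride, CC(C)(C)[Si](C)(C)Cl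
Why: exhaustive silylation of both phenols and the acid gives a silyl ester that can be turned into the acid chloride without acid.

Step 8
Reactants: 12 tert-butyldimethylsilyl 3,4-bis(tert-butyldimethylsilyloxy)benzoate; 13 (trimethylsilyl)diazomethane
Product: 15 1-[3,4-bis(tert-butyldimethylsilyloxy)phenyl]-2-diazoethan-1-one, via acid chloride 14 (not isolated)
Conditions: (COCl)2, DMF (cat.), CH2Cl2, 0 °C → rt, concentrate; then 13, MeCN/THF, 0 °C
Reagents that add atoms: none
Why: oxalyl chloride/DMF converts a silyl ester directly into the acid chloride under neutral conditions, and acylation of the silyl diazomethane with loss of the silyl group (first stage of the Arndt–Eistert sequence) gives the α-diazo ketone.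

Step 9
Reactants: 16 allyl acetoacetate; 7 (S)-lavandulyl iodide (2 equiv)
Product: 18 allyl 4,4-bis(lavandulyl)-3-oxobutanoate, via mono-lavandulyl keto ester 17 (not isolated)
Conditions: NaH, THF, 0 °C; n-BuLi; 7, 0 °C → rt; then LDA, −78 °C; 7, DMPU, −78 °C → rt
Reagents that add atoms: none
Why: γ-alkylation of the acetoacetate dianion, run twice in one flask, since the γ-carbanion is the most nucleophilic site and should displace the primary iodide without touching the lavandulyl stereocentres.

Step 10
Reactants: 18 allyl 4,4-bis(lavandulyl)-3-oxobutanoate; 10 triethyl[(4-iodo-2-methylbutan-2-yl)oxy]silane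
Product: 19 allyl 4,4-bis(lavandulyl)-2-[3-methyl-3-(triethylsilyloxy)butyl]-3-oxobutanoate (epimers at C2)
Conditions: NaH, DMF, 0 → 50 °C
Reagents that add atoms: none
Why: C-alkylation of the β-keto ester monoanion with a primary iodide puts the future C5 side chain in place while that carbon is still unhindered; the new centre is lost in the next step.

Step 11
Reactants: 19 allyl 4,4-bis(lavandulyl)-2-[3-methyl-3-(triethylsilyloxy)butyl]-3-oxobutanoate
Product: 20 1,1-bis(lavandulyl)-6-methyl-6-(triethylsilyloxy)heptan-2-one
Conditions: Pd(PPh3)4 (5 mol %), morpholine, THF, rt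
Reagents that add atoms: none
Why: Pd(0)-catalysed deallylation (Tsuji–Trost type) frees the β-keto acid, which should decarboxylate at room temperature, far below the temperature at which the 1,5-diene units could rearrange.

Step 12
Reactants: 20 1,1-bis(lavandulyl)-6-methyl-6-(triethylsilyloxy)heptan-2-one; 21 dimethyl oxalate
Product: 22 methyl 5,5-bis(lavandulyl)-3-[3-methyl-3-(triethylsilyloxy)butyl]-2,4-dioxopentanoate (present as the chelated enol)
Conditions: LiHMDS, THF, −78 °C; then 21, −78 → 0 °C; cold 1 M HCl work-up
Reagents that add atoms: none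
Why: crossed Claisen condensation with oxalate at the kinetic enolate of the CH2 side (the other α-carbon is a hindered methine), and the acidic 1,3-dicarbonyl product is held as its enolate so that it does not react further.

Step 13
Reactants: 22 methyl 5,5-bis(lavandulyl)-3-[3-methyl-3-(triethylsilyloxy)butyl]-2,4-dioxopentanoate
Product: 23 methyl 2-oxo-2-{3-lavandulyl-6,6-dimethyl-1-[3-methyl-3-(triethylsilyloxy)butyl]-2-oxo-5-prenylcyclohexyl}acetate (ring C1 and C5 as in the target, oxalyl cis to prenyl; epimers at ring C3)
Conditions: Hg(OTf)2 (5 mol %), MeNO2, 0 °C → rt; Et3N quench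
Reagents that add atoms: none
Why: Proposed new method: Hg(II) should bind the less hindered 1,1-disubstituted C=C of either lavandulyl group (the two are the same in constitution), the enol carbon of the 1,3-dicarbonyl unit (future C5) should attack its tertiary terminus (future C6) in a 6-exo Markovnikov closure, and the C–Hg bond should be protonated by the TfOH released so that the catalyst turns over; the closest known reaction types are Hg(OTf)2-catalysed olefin cyclisation by carbon nucleophiles at isopropenyl groups, the Hg(OTf)2-catalysed Conia-ene cyclisation of alkynyl β-keto esters and cation–olefin cyclisations ended at the α-carbon of a β-dicarbonyl unit; a chair transition state with the C7 prenyl group equatorial, and the hydrogen-bonded enol holding the C4 acyl group in the enol plane (hence equatorial, cis to prenyl), should set C5 relative to C7, and each molecule has only one C–H acid, so the second lavandulyl group has no carbon nucleophile left.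

Step 14
Reactants: 23 methyl 2-oxo-2-{3-lavandulyl-6,6-dimethyl-1-[3-methyl-3-(triethylsilyloxy)butyl]-2-oxo-5-prenylcyclohexyl}acetate
Product: 24 1-lavandulyl-4,4-dimethyl-5-[3-methyl-3-(triethylsilyloxy)butyl]-3-prenylbicyclo[3.2.1]octane-6,7,8-trione (3-prenyl syn to the C6–C7 diketone bridge)
Conditions: LiHMDS, THF, −78 → −20 °C; AcOH quench at −78 °C
Reagents that add atoms: none
Why: intramolecular Claisen (Dieckmann-type) acylation in which the only enolisable carbon (future C1) attacks the ester carbon (future C2); the two-carbon bridge can only form on the face of C5 that carries the oxalyl group, so both C1 epimers should converge on one quaternary centre.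

Step 15
Reactants: 24 1-lavandulyl-4,4-dimethyl-5-[3-methyl-3-(triethylsilyloxy)butyl]-3-prenylbicyclo[3.2.1]octane-6,7,8-trione; 15 1-[3,4-bis(tert-butyldimethylsilyloxy)phenyl]-2-diazoethan-1-one
Product: 25 tris-silyl ether of the target: 3-[3,4-bis(tert-butyldimethylsilyloxy)benzoyl]-2-hydroxy-1-lavandulyl-6,6-dimethyl-5-[3-methyl-3-(triethylsilyloxy)butyl]-7-prenylbicyclo[3.3.1]non-2-ene-4,9-dione
Conditions: Sc(OTf)3 (20 mol %), 4 Å MS, CH2Cl2, −40 → 0 °C
Reagents that add atoms: none
Why: Proposed new method: Sc(III) should chelate the coplanar C2/C4 vicinal diketone of 24, the diazo carbon of 15 should add to one of these carbonyls from the face next to the small C9 bridge, and the β-oxido diazonium should lose N2 with a 1,2-shift of the neighbouring acyl carbon, which places the new carbon (C3, already carrying the aroyl group) between C2 and C4 before enolisation to the chelated β-triketone. The closest known reaction types are the Lewis-acid-promoted Tiffeneau–Demjanov (Büchner–Curtius–Schlotterbeck) homologation of ketones with diazo carbonyl compounds and the acyl-migration ring enlargement of vicinal di- and triketones with diazoalkanes; a bridged non-enolisable tricarbonyl compound and an α-diazo aryl ketone have not been combined in this way. No ring is closed: the five-membered ring C1–C2–C4–C5–C9 grows to the six-membered ring C1–C2–C3–C4–C5–C9 and the carbocycle is untouched. No stereocentre is created (C3 is sp2 in the enol and the transient carbinol centre disappears in the shift), and C1, C5 and C7 are not affected. The step needs attack at the diketone rather than at C9, which is flanked by two quaternary centres and is not chelated, and migration of the acyl carbon rather than the bridgehead carbon, which is quaternary and itself acyl-substituted and so should migrate poorly; which of the two carbonyls is attacked does not matter, because acyl migration from either adduct gives the same product.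

Step 16
Reactants: 25 tris-silyl ether of the target
Product: 26 target CNP0148616.1, 3-(3,4-dihydroxybenzoyl)-2-hydroxy-5-(3-hydroxy-3-methylbutyl)-1-lavandulyl-6,6-dimethyl-7-prenylbicyclo[3.3.1]non-2-ene-4,9-dione (configuration as in the given SMILES, 7-prenyl syn to the C2–C4 bridge)
Conditions: HF·pyridine, pyridine, THF, 0 °C → rt
Reagents that add atoms: none
Why: buffered fluoride should cleave the two aryl TBS ethers and the tertiary TES ether in one operation without the strong acid that would add the enol to a prenyl group.

**Compound list**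
1 | (S)-4-benzyl-1,3-oxazolidin-2-one | O=C1N[C@@H](Cc2ccccc2)CO1 | starting material
2 | 3-methylbut-2-enoyl chloride | CC(C)=CC(Cl)=O | starting material
3 | (S)-4-benzyl-3-(3-methylbut-2-enoyl)-1,3-oxazolidin-2-one | CC(C)=CC(=O)N1[C@@H](Cc2ccccc2)COC1=O | intermediate
4 | prenyl bromide | CC(C)=CCBr | starting material
5 | (S)-4-benzyl-3-[(2S)-5-methyl-2-(prop-1-en-2-yl)hex-4-enoyl]-1,3-oxazolidin-2-one | C=C(C)[C@H](CC=C(C)C)C(=O)N1[C@@H](Cc2ccccc2)COC1=O | intermediate
6 | (S)-lavandulol | C=C(C)[C@H](CC=C(C)C)CO | intermediate
7 | (S)-lavandulyl iodide | C=C(C)[C@H](CC=C(C)C)CI | intermediate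
8 | 3-methylbutane-1,3-diol | CC(C)(O)CCO | starting material
9 | 4-iodo-2-methylbutan-2-ol | CC(C)(O)CCI | intermediate
10 | triethyl[(4-iodo-2-methylbutan-2-yl)oxy]silane | CC[Si](CC)(CC)OC(C)(C)CCI | intermediate
11 | 3,4-dihydroxybenzoic acid | OC(=O)c1ccc(O)c(O)c1 | starting material
12 | tert-butyldimethylsilyl 3,4-bis(tert-butyldimethylsilyloxy)benzoate | CC(C)(C)[Si](C)(C)OC(=O)c1ccc(O[Si](C)(C)C(C)(C)C)c(O[Si](C)(C)C(C)(C)C)c1 | intermediate
13 | (trimethylsilyl)diazomethane | C[Si](C)(C)C=[N+]=[N-] | starting material
14 | 3,4-bis(tert-butyldimethylsilyloxy)benzoyl chloride | ClC(=O)c1ccc(O[Si](C)(C)C(C)(C)C)c(O[Si](C)(C)C(C)(C)C)c1 | intermediate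
15 | 1-[3,4-bis(tert-butyldimethylsilyloxy)phenyl]-2-diazoethan-1-one | [N-]=[N+]=CC(=O)c1ccc(O[Si](C)(C)C(C)(C)C)c(O[Si](C)(C)C(C)(C)C)c1 | intermediate
16 | allyl acetoacetate | CC(=O)CC(=O)OCC=C | starting material
17 | allyl 4-lavandulyl-3-oxobutanoate | C=CCOC(=O)CC(=O)CC[C@@H](CC=C(C)C)C(C)=C | intermediate
18 | allyl 4,4-bis(lavandulyl)-3-oxobutanoate | C=CCOC(=O)CC(=O)C(C[C@@H](CC=C(C)C)C(C)=C)C[C@@H](CC=C(C)C)C(C)=C | intermediate
19 | allyl 4,4-bis(lavandulyl)-2-[3-methyl-3-(triethylsilyloxy)butyl]-3-oxobutanoate | C=CCOC(=O)C(CCC(C)(C)O[Si](CC)(CC)CC)C(=O)C(C[C@@H](CC=C(C)C)C(C)=C)C[C@@H](CC=C(C)C)C(C)=C | intermediate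
20 | 1,1-bis(lavandulyl)-6-methyl-6-(triethylsilyloxy)heptan-2-one | CC[Si](CC)(CC)OC(C)(C)CCCC(=O)C(C[C@@H](CC=C(C)C)C(C)=C)C[C@@H](CC=C(C)C)C(C)=C | intermediate
21 | dimethyl oxalate | COC(=O)C(=O)OC | starting material
22 | methyl 5,5-bis(lavandulyl)-3-[3-methyl-3-(triethylsilyloxy)butyl]-2,4-dioxopentanoate (keto form shown) | COC(=O)C(=O)C(CCC(C)(C)O[Si](CC)(CC)CC)C(=O)C(C[C@@H](CC=C(C)C)C(C)=C)C[C@@H](CC=C(C)C)C(C)=C | intermediate
23 | methyl 2-oxo-2-{3-lavandulyl-6,6-dimethyl-1-[3-methyl-3-(triethylsilyloxy)butyl]-2-oxo-5-prenylcyclohexyl}acetate | COC(=O)C(=O)[C@@]1(CCC(C)(C)O[Si](CC)(CC)CC)C(=O)C(C[C@@H](CC=C(C)C)C(C)=C)C[C@@H](CC=C(C)C)C1(C)C | intermediate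
24 | 1-lavandulyl-4,4-dimethyl-5-[3-methyl-3-(triethylsilyloxy)butyl]-3-prenylbicyclo[3.2.1]octane-6,7,8-trione | C=C(C)[C@H](CC=C(C)C)C[C@@]12C[C@@H](CC=C(C)C)C(C)(C)[C@@](CCC(C)(C)O[Si](CC)(CC)CC)(C(=O)C1=O)C2=O | intermediate
25 | tris-silyl ether of the target | C=C(C)[C@H](CC=C(C)C)C[C@@]12C[C@@H](CC=C(C)C)C(C)(C)[C@@](CCC(C)(C)O[Si](CC)(CC)CC)(C(=O)C(C(=O)c3ccc(O[Si](C)(C)C(C)(C)C)c(O[Si](C)(C)C(C)(C)C)c3)=C1O)C2=O | intermediate
26 | CNP0148616.1 | C=C(C)[C@H](CC=C(C)C)C[C@@]12C[C@@H](CC=C(C)C)C(C)(C)[C@@](CCC(C)(C)O)(C(=O)C(C(=O)c3ccc(O)c(O)c3)=C1O)C2=O | target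

**Summary**
Total step count: 16. Longest linear sequence: 12 steps (steps 1–4, then 9–16).

**Steps most likely to fail**

Step 13 (proposed new method). The enol may attack through the C9 carbonyl oxygen instead of carbon and give a cyclic enol ether. Traces of triflic acid may protonate the trisubstituted prenyl double bonds and start cation–olefin cyclisation inside a lavandulyl unit, or isomerise the remaining isopropenyl group. Facial control at C5 may be weaker than the chair model predicts. The fallback uses known reaction types and sets out from 22. Mukaiyama hydration (Co(acac)2, PhSiH3, O2, i-PrOH), which prefers 1,1-disubstituted over trisubstituted alkenes, is run to partial conversion to give the mono-tertiary alcohol of 22, F1, with recovery of unreacted 22. Ionisation of the free tertiary alcohol with BF3·OEt2 in CH2Cl2 at −40 °C (acid-catalysed tert-alkylation of a β-dicarbonyl enol, reversible at oxygen and irreversible at carbon) then closes the C5–C6 bond and comes back to the route at 23.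

Step 15 (proposed new method). The bridgehead carbon may migrate instead of the acyl carbon, which would give an isomeric 1,2-diketone. The oxido diazonium may close to a spiro-epoxide. The Lewis acid may be sequestered by the β-triketone product or may loosen silyl ethers. The fallback is stepwise, uses known chemistry and sets out from 24. The lithium derivative of 15 (LDA, THF, −78 °C) adds to the diketone in an aldol-type reaction without any Lewis acid to give the α-diazo-β-hydroxy ketone F2 (either carbonyl may be attacked; both adducts converge). Rh2(OAc)4 in CH2Cl2 at rt then forms the carbenoid, which undergoes the known 1,2-shift ring expansion of β-hydroxy-α-diazo ketones and comes back to the route at 25.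

Step 14. Methoxide released in the Claisen closure may reopen the strained, non-enolisable trione (retro-Claisen), or the enolate oxygen may be acylated to give an enol lactone. The fallback avoids any alkoxide and sets out from 23. The α-keto methyl ester is hydrolysed selectively (LiOH, THF/H2O, 0 °C) to the α-keto acid F3. This is converted with DCC and pentafluorophenol into the pentafluorophenyl ester F4. Soft enolisation of the ketone with MgBr2·OEt2 and i-Pr2NEt in CH2Cl2 then gives direct C-acylation and comes back to the route at 24.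

**Further compounds**
F1 | step 13 | methyl 5-lavandulyl-5-[(2R)-2-(2-hydroxypropan-2-yl)-5-methylhex-4-en-1-yl]-3-[3-methyl-3-(triethylsilyloxy)butyl]-2,4-dioxopentanoate | COC(=O)C(=O)C(CCC(C)(C)O[Si](CC)(CC)CC)C(=O)C(C[C@@H](CC=C(C)C)C(C)=C)C[C@@H](CC=C(C)C)C(C)(C)O
F2 | step 15 | α-diazo-β-hydroxy ketone from addition of lithiated 15 to the C6 carbonyl of 24 (carbinol configuration not defined) | C=C(C)[C@H](CC=C(C)C)C[C@@]12C[C@@H](CC=C(C)C)C(C)(C)[C@@](CCC(C)(C)O[Si](CC)(CC)CC)(C(=O)C1(O)C(=[N+]=[N-])C(=O)c1ccc(O[Si](C)(C)C(C)(C)C)c(O[Si](C)(C)C(C)(C)C)c1)C2=O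
F3 | step 14 | 2-oxo-2-{3-lavandulyl-6,6-dimethyl-1-[3-methyl-3-(triethylsilyloxy)butyl]-2-oxo-5-prenylcyclohexyl}acetic acid | OC(=O)C(=O)[C@@]1(CCC(C)(C)O[Si](CC)(CC)CC)C(=O)C(C[C@@H](CC=C(C)C)C(C)=C)C[C@@H](CC=C(C)C)C1(C)C
F4 | step 14 | pentafluorophenyl ester of F3 | O=C(Oc1c(F)c(F)c(F)c(F)c1F)C(=O)[C@@]1(CCC(C)(C)O[Si](CC)(CC)CC)C(=O)C(C[C@@H](CC=C(C)C)C(C)=C)C[C@@H](CC=C(C)C)C1(C)C
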